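**Plan**
1. Retrosynthesis: ring D is cut at C13–C16 (vinyl radical 5-exo closure, C15 ketone by late allylic oxidation). Rings B and C are then cut together across C8–C9 and C13–C14, an intramolecular Diels–Alder reaction of an O20-bound 2-(2-bromoallyl)acrylate (C7, C8=C14, C15–C17) with a C10-bound (E,E)-1-silyl diene (C9=C11–C12=C13). Ring A is cut at C10–C9, C10–C20 and C5–C6 back to a 4,4-disubstituted cyclohexenone.
2. Enabling feature: C8–C9 is the one bond shared by δ-lactone ring B (C7, C8, C9, C10, C20, O) and carbocycle C (C8, C9, C11–C14). The quaternary C10 carries both C9 and the C20–O arm, so diene and dienophile hang four atoms apart on one carbon.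
3. Forward order: ring A (catalytic Diels–Alder, tethered radical addition, alkynylation), then diene and acrylate are attached, rings B and C form in one step, ring D by radical cyclization, C15 is oxidized last.
4. Stereochemistry: C4 comes from the enantioselective Diels–Alder catalyst; C5, C10 and C1 are relayed from C4 within ring A; C9 and C8 are relayed from C10 in the key step; C13 is fixed by the C15 bridge.
5. Temporary elements: a C19–O–SiMe2–C6 tether delivers C6 cis to C19, masks both oxygens and is opened late to C19–OAc and C6–OH. The diene SiMe3 is removed with allylic transposition, which places the alkene at C12=C13 for ring D.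

Key step: step 18

Assumption: atoms are numbered as in ent-kaurane (C1–C20), and in step 2 the catalyst enantiomer (both are commercial) is taken to be the one that delivers the (R)-aldehyde 4, written here as the (R)-catalyst.

**Step 1**
Reactants: 1 methyl vinyl ketone
Product: 2 2-(triisopropylsilyloxy)buta-1,3-diene
Conditions: TIPSOTf, Et3N, Et2O, 0 °C to rt
Reagents that add atoms: triisopropylsilyl trifluoromethanesulfonate, CC(C)[Si](OS(=O)(=O)C(F)(F)F)(C(C)C)C(C)C
Why: Silyl enol ether formation by O-silylation of the amine-generated enolate of the enone gives the 2-siloxy diene.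

**Step 2**
Reactants: 2 2-(triisopropylsilyloxy)buta-1,3-diene; 3 methacrolein
Product: 4 (R)-1-methyl-4-(triisopropylsilyloxy)cyclohex-3-ene-1-carbaldehyde
Conditions: (R)-o-tolyl-CBS-oxazaborolidine (10 mol %), Tf2NH (10 mol %), CH2Cl2, −78 °C
Reagents that add atoms: none
Why: Catalytic enantioselective Diels–Alder reaction with a protonated oxazaborolidine; the siloxy group enforces the 1,4 ("para") orientation and the catalyst shields one face of the bound s-trans enal, which sets the quaternary C4.

**Step 3**
Reactants: 4 (R)-1-methyl-4-(triisopropylsilyloxy)cyclohex-3-ene-1-carbaldehyde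
Product: 5 (R)-[1-methyl-4-(triisopropylsilyloxy)cyclohex-3-en-1-yl]methanol
Conditions: NaBH4, EtOH, 0 °C
Reagents that add atoms: none
Why: Borohydride reduction of the neopentyl aldehyde (C19) while the ketone stays masked as its silyl enol ether, whose position keeps the molecule chiral.

**Step 4**
Reactants: 5 (R)-[1-methyl-4-(triisopropylsilyloxy)cyclohex-3-en-1-yl]methanol
Product: 6 (R)-4-(hydroxymethyl)-4-methylcyclohex-2-en-1-one
Conditions: Pd(OAc)2 (1.1 equiv), MeCN, rt
Reagents that add atoms: none
Why: Saegusa–Ito oxidation; the enol ether already lies between C1 and C10, so palladation at C10 and β-hydride loss from C5 should give only the C10=C5 enone with C4 untouched.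

**Step 5**
Reactants: 6 (R)-4-(hydroxymethyl)-4-methylcyclohex-2-en-1-one
Product: 7 (R)-4-(hydroxymethyl)-2-iodo-4-methylcyclohex-2-en-1-one
Conditions: I2, pyridine, CH2Cl2, 0 °C to rt
Reagents that add atoms: iodine, II
Why: α-Iodination of an enone by reversible pyridine conjugate addition, iodination of the enolate and elimination, placing iodine on C10.

**Step 6**
Reactants: 7 (R)-4-(hydroxymethyl)-2-iodo-4-methylcyclohex-2-en-1-one
Product: 8 methyl (R)-3-(hydroxymethyl)-3-methyl-6-oxocyclohex-1-ene-1-carboxylate
Conditions: CO (1 atm), MeOH, PdCl2(PPh3)2 (5 mol %), Et3N, DMF, 50 °C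
Reagents that add atoms: carbon monoxide, [C-]#[O+]; methanol, CO
Why: Pd-catalysed methoxycarbonylation of the vinyl iodide through an acyl-palladium species installs C20; the C19 hydroxyl cannot trap it intramolecularly because that lactone would hold a bridgehead alkene.

**Step 7**
Reactants: 8 methyl (R)-3-(hydroxymethyl)-3-methyl-6-oxocyclohex-1-ene-1-carboxylate
Product: 9 methyl (R)-3-{[(bromomethyl)dimethylsilyl]oxymethyl}-3-methyl-6-oxocyclohex-1-ene-1-carboxylate
Conditions: BrCH2SiMe2Cl, imidazole, CH2Cl2, 0 °C
Reagents that add atoms: (bromomethyl)chlorodimethylsilane, C[Si](C)(Cl)CBr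
Why: Silyl ether formation at the primary C19 alcohol installs the silicon tether and radical precursor under conditions too mild to harm the alkylidene keto ester.

**Step 8**
Reactants: 9 methyl (R)-3-{[(bromomethyl)dimethylsilyl]oxymethyl}-3-methyl-6-oxocyclohex-1-ene-1-carboxylate
Product: 10 ring A keto ester with the C19–O–SiMe2–C6 bridge cis-fused at C4–C5 (C10 epimers and enol)
Conditions: Bu3SnH, AIBN, PhH, 80 °C, slow addition
Reagents that add atoms: none
Why: Silicon-tethered radical conjugate addition (Nishiyama–Stork type); the nucleophilic silylmethyl radical adds 6-exo to the doubly activated C5, and because the O–Si–C tether on C19 can only span a cis ring junction C6 arrives cis to C19, which sets C5, the C10 radical then taking hydrogen from the stannane.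

**Step 9**
Reactants: 10 ring A keto ester with the C19–O–SiMe2–C6 bridge
Product: 11 C10-ethynyl keto ester (ethynyl trans to C6, CO2Me cis to C6)
Conditions: TMS-EBX, TBAF (1.1 equiv, added last), THF, −78 °C
Reagents that add atoms: 1-[(trimethylsilyl)ethynyl]-1,2-benziodoxol-3(1H)-one, C[Si](C)(C)C#CI1OC(=O)c2ccccc12
Why: Electrophilic α-alkynylation of a β-keto ester enolate with a hypervalent iodine ethynyl donor; the slim electrophile should attack C10 of the cis-fused bicyclic enolate on the convex face, anti to the vicinal C5–C6 bond, which sets C10 with the ester (C20) cis to C6.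

**Step 10**
Reactants: 11 C10-ethynyl keto ester
Product: 12 ring A C1,C20-diol alkyne (C1–OH cis to C20)
Conditions: LiBH4, THF, 0 °C to rt
Reagents that add atoms: none
Why: Borohydride reduction of the ketone and then of the β-hydroxy ester; hydride should attack C1 axially on the face of the small ethynyl group, anti to the ester, which gives the equatorial C1 alcohol cis to C20.

**Step 11**
Reactants: 12 ring A C1,C20-diol alkyne
Product: 13 (E)-2-(tributylstannyl)vinyl diol
Conditions: Bu3SnH, PdCl2(PPh3)2 (2 mol %), THF, 0 °C
Reagents that add atoms: tributyltin hydride, CCCC[SnH](CCCC)CCCC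
Why: Pd-catalysed syn-hydrostannylation of a terminal alkyne; the quaternary propargylic C10 sends tin to the terminal carbon C11, which gives the (E)-vinylstannane.

**Step 12**
Reactants: 13 (E)-2-(tributylstannyl)vinyl diol; 14 (E)-(2-bromovinyl)trimethylsilane
Product: 15 (1E,3E)-4-(trimethylsilyl)buta-1,3-dienyl diol
Conditions: Pd(PPh3)4 (5 mol %), CuI, DMF, 40 °C
Reagents that add atoms: none
Why: Stille coupling of two (E)-alkenyl partners proceeds with retention at both, which gives the (E,E)-1-silyl diene C9=C11–C12=C13; hydroxyls and the siloxane are tolerated.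

**Step 13**
Reactants: 16 triethyl phosphonoacetate; 17 2,3-dibromopropene
Product: 18 ethyl 4-bromo-2-(diethoxyphosphoryl)pent-4-enoate
Conditions: NaH, THF, 0 °C to rt
Reagents that add atoms: none
Why: C-alkylation of the phosphonoacetate anion at the allylic bromide; the vinylic bromide does not undergo SN2 displacement.

**Step 14**
Reactants: 18 ethyl 4-bromo-2-(diethoxyphosphoryl)pent-4-enoate
Product: 19 ethyl 4-bromo-2-methylenepent-4-enoate
Conditions: HCHO (37% aq.), K2CO3, THF/H2O, rt
Reagents that add atoms: formaldehyde, C=O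
Why: Horner–Wadsworth–Emmons olefination with formaldehyde turns the α-substituted phosphonoacetate into the 2-substituted acrylate.

**Step 15**
Reactants: 19 ethyl 4-bromo-2-methylenepent-4-enoate
Product: 20 4-bromo-2-methylenepent-4-enoic acid
Conditions: LiOH, THF/H2O, 0 °C; then HCl (aq.)
Reagents that add atoms: lithium hydroxide, [Li+].[OH-]
Why: Saponification of the ethyl ester at low temperature; hydroxide does not displace the vinylic bromide.

**Step 16**
Reactants: 15 (1E,3E)-4-(trimethylsilyl)buta-1,3-dienyl diol; 20 4-bromo-2-methylenepent-4-enoic acid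
Product: 21 C20 4-bromo-2-methylenepent-4-enoate of diol 15 (C1–OH free)
Conditions: EDC·HCl, DMAP, CH2Cl2, 0 °C
Reagents that add atoms: none
Why: Carbodiimide (Steglich) esterification should select the primary C20 hydroxyl over the secondary C1 hydroxyl next to the quaternary C10.

**Step 17**
Reactants: 21 C20 4-bromo-2-methylenepent-4-enoate (C1–OH free)
Product: 22 C1 acetate, the triene precursor of the cycloaddition
Conditions: Ac2O, Et3N, DMAP, CH2Cl2, rt
Reagents that add atoms: acetic anhydride, CC(=O)OC(C)=O
Why: DMAP-catalysed acetylation of the remaining secondary alcohol; the siloxane, the silyl diene and the acrylate are stable to these non-acidic conditions.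

**Step 18**
Reactants: 22 C1 acetate, the triene precursor
Product: 23 cycloadduct with rings A, B and C: 7,20-lactone, C11=C12 alkene, C13–SiMe3 cis to C10, 2-bromoallyl on C8 syn to H9
Conditions: PhMe (0.01 M), BHT, 180 °C, sealed tube
Reagents that add atoms: none
Why: Thermal intramolecular Diels–Alder reaction (closest type: ester-tethered decatrienoate cycloaddition) between the C9=C11–C12=C13 (E,E)-silyl diene on C10 and the O20-bound acrylate C8=C14, forming C8–C9 and C13–C14 in one concerted, asynchronous [4+2] event. Ring C (C8, C9, C11, C12, C13, C14) closes as the cycloaddition ring and lactone ring B (C7, C8, C9, C10, C20, O) closes as the four-atom tether ring, both through the C8–C9 bond. C9 is set by the diene face: the C20 arm must stand perpendicular to the diene, and the rotamer that turns C11 toward the C1 methine rather than toward C5, which carries C6 and the quaternary C4, gives H9 anti to C20 as in the target. C8 is set by the tether carbonyl C7 lying endo under the diene, the array in which the near-planar ester can span C8 and C10, so the 2-bromoallyl arm (C15) ends syn to H9; C13 follows from the E-silyl group and is erased in step 19. The selectivities needed are this endo and facial pair, supported by the quaternary C10 (tether compression, no allylic hydrogen for 1,5-shifts) and by the equatorial C1 acetate and the cis-fused siloxane that hold ring A in one chair; the SiMe3 group keeps the diene E,E and the unactivated 2-bromoallyl alkene should not compete as a dienophile.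

**Step 19**
Reactants: 23 cycloadduct
Product: 24 Δ12 lactone (C12=C13 alkene, C11 methylene, siloxane intact)
Conditions: TFA, CH2Cl2, 0 °C
Reagents that add atoms: none
Why: Protodesilylation of an allylsilane (SE2′): the proton adds at C11 and the β-silyl cation loses SiMe3, which moves the alkene to C12=C13 and removes the C13 stereocenter.

**Step 20**
Reactants: 24 Δ12 lactone
Product: 26 C19 acetate C6 alcohol, via acetoxysilane 25 (not isolated)
Conditions: Ac2O, TMSOTf (5 mol %), CH2Cl2, −20 °C; then KF, KHCO3, H2O2 (30%), THF/MeOH, rt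
Reagents that add atoms: acetic anhydride, CC(=O)OC(C)=O; hydrogen peroxide, OO
Why: Lewis-acid acylative cleavage of the Si–O bond puts the acetate on O19 and leaves an acetoxysilane, whose C–Si bond is then oxidized with retention in a Tamao–Fleming oxidation to the C6 alcohol, so the two oxygens of the tether emerge differentiated.

**Step 21**
Reactants: 26 C19 acetate C6 alcohol
Product: 27 1α,19-diacetoxy-6-hydroxy-6,7-seco-ent-kaur-16-en-7,20-olide
Conditions: Bu3SnH, AIBN, PhH, 80 °C
Reagents that add atoms: none
Why: Vinyl radical 5-exo-trig cyclization; the C16 radical, held on C8 through C15, can reach C13 only on the face of C15, which closes ring D, sets C13 and leaves the 16-exo-methylene after hydrogen transfer to C12.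

**Step 22**
Reactants: 27 1α,19-diacetoxy-6-hydroxy-6,7-seco-ent-kaur-16-en-7,20-olide
Product: 28 15-hydroxy derivative of 27 (either C15 epimer)
Conditions: SeO2 (0.5 equiv), t-BuOOH, CH2Cl2, rt
Reagents that add atoms: selenium dioxide, O=[Se]=O (oxygen, replenished by tert-butyl hydroperoxide, CC(C)(C)OO)
Why: Selenium dioxide allylic oxidation (ene reaction, then [2,3]-shift) hydroxylates C15, the only non-bridgehead allylic position of the exocyclic alkene; the C15 configuration is lost in the next step.

**Step 23**
Reactants: 28 15-hydroxy derivative of 27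
Product: 29 CNP0105570.2, 1α,19-diacetoxy-6-hydroxy-15-oxo-6,7-seco-ent-kaur-16-en-7,20-olide
Conditions: MnO2, CH2Cl2, rt
Reagents that add atoms: none
Why: MnO2 oxidizes the allylic C15 alcohol to the exo-methylene ketone and should leave the saturated primary C6 alcohol untouched.

**Compound list**
1 | methyl vinyl ketone | CC(=O)C=C | starting material
2 | 2-(triisopropylsilyloxy)buta-1,3-diene | C=CC(=C)O[Si](C(C)C)(C(C)C)C(C)C | intermediate
3 | methacrolein | CC(=C)C=O | starting material
4 | (R)-1-methyl-4-(triisopropylsilyloxy)cyclohex-3-ene-1-carbaldehyde | CC(C)[Si](OC1=CC[C@](C)(C=O)CC1)(C(C)C)C(C)C | intermediate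
5 | (R)-[1-methyl-4-(triisopropylsilyloxy)cyclohex-3-en-1-yl]methanol | CC(C)[Si](OC1=CC[C@](C)(CO)CC1)(C(C)C)C(C)C | intermediate
6 | (R)-4-(hydroxymethyl)-4-methylcyclohex-2-en-1-one | O=C1CC[C@@](C)(CO)C=C1 | intermediate
7 | (R)-4-(hydroxymethyl)-2-iodo-4-methylcyclohex-2-en-1-one | O=C1CC[C@@](C)(CO)C=C1I | intermediate
8 | methyl (R)-3-(hydroxymethyl)-3-methyl-6-oxocyclohex-1-ene-1-carboxylate | O=C1CC[C@@](C)(CO)C=C1C(=O)OC | intermediate
9 | methyl (R)-3-{[(bromomethyl)dimethylsilyl]oxymethyl}-3-methyl-6-oxocyclohex-1-ene-1-carboxylate | O=C1CC[C@@](C)(CO[Si](C)(C)CBr)C=C1C(=O)OC | intermediate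
10 | ring A keto ester, C19–O–SiMe2–C6 bridge cis-fused at C4–C5, C10 unassigned | O=C1CC[C@@]2(C)CO[Si](C)(C)C[C@H]2C1C(=O)OC | intermediate
11 | C10-ethynyl keto ester, ethynyl trans to C6 | O=C1CC[C@@]2(C)CO[Si](C)(C)C[C@H]2[C@@]1(C#C)C(=O)OC | intermediate
12 | ring A C1,C20-diol alkyne, C1–OH cis to C20 | O[C@H]1CC[C@@]2(C)CO[Si](C)(C)C[C@H]2[C@@]1(C#C)CO | intermediate
13 | (E)-2-(tributylstannyl)vinyl diol | O[C@H]1CC[C@@]2(C)CO[Si](C)(C)C[C@H]2[C@@]1(/C=C/[Sn](CCCC)(CCCC)CCCC)CO | intermediate
14 | (E)-(2-bromovinyl)trimethylsilane | C[Si](C)(C)/C=C/Br | starting material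
15 | (1E,3E)-4-(trimethylsilyl)buta-1,3-dienyl diol | O[C@H]1CC[C@@]2(C)CO[Si](C)(C)C[C@H]2[C@@]1(/C=C/C=C/[Si](C)(C)C)CO | intermediate
16 | triethyl phosphonoacetate | CCOC(=O)CP(=O)(OCC)OCC | starting material
17 | 2,3-dibromopropene | C=C(Br)CBr | starting material
18 | ethyl 4-bromo-2-(diethoxyphosphoryl)pent-4-enoate | CCOC(=O)C(CC(Br)=C)P(=O)(OCC)OCC | intermediate
19 | ethyl 4-bromo-2-methylenepent-4-enoate | CCOC(=O)C(=C)CC(Br)=C | intermediate
20 | 4-bromo-2-methylenepent-4-enoic acid | OC(=O)C(=C)CC(Br)=C | intermediate
21 | C20 4-bromo-2-methylenepent-4-enoate of 15, C1–OH free | O[C@H]1CC[C@@]2(C)CO[Si](C)(C)C[C@H]2[C@@]1(/C=C/C=C/[Si](C)(C)C)COC(=O)C(=C)CC(Br)=C | intermediate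
22 | C1 acetate of 21, triene precursor | CC(=O)O[C@H]1CC[C@@]2(C)CO[Si](C)(C)C[C@H]2[C@@]1(/C=C/C=C/[Si](C)(C)C)COC(=O)C(=C)CC(Br)=C | intermediate
23 | cycloadduct: 7,20-lactone, C11=C12, C13–SiMe3, C8 2-bromoallyl | C=C(Br)C[C@]12C[C@@H]([Si](C)(C)C)C=C[C@H]1[C@]3(COC2=O)[C@@H](OC(C)=O)CC[C@@]4(C)CO[Si](C)(C)C[C@@H]34 | intermediate
24 | Δ12 lactone, siloxane intact | C=C(Br)C[C@]12CC=CC[C@H]1[C@]3(COC2=O)[C@@H](OC(C)=O)CC[C@@]4(C)CO[Si](C)(C)C[C@@H]34 | intermediate
25 | C19 acetate with C6–SiMe2OAc (acetoxysilane) | C=C(Br)C[C@]12CC=CC[C@H]1[C@]1(COC2=O)[C@@H](OC(C)=O)CC[C@@](C)(COC(C)=O)[C@H]1C[Si](C)(C)OC(C)=O | intermediate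
26 | C19 acetate C6 alcohol | C=C(Br)C[C@]12CC=CC[C@H]1[C@]1(COC2=O)[C@@H](OC(C)=O)CC[C@@](C)(COC(C)=O)[C@H]1CO | intermediate
27 | 1α,19-diacetoxy-6-hydroxy-6,7-seco-ent-kaur-16-en-7,20-olide | C=C1C[C@]23C[C@H]1CC[C@H]2[C@]1(COC3=O)[C@@H](OC(C)=O)CC[C@@](C)(COC(C)=O)[C@H]1CO | intermediate
28 | 15-hydroxy derivative of 27, C15 unassigned | C=C1C(O)[C@]23C[C@H]1CC[C@H]2[C@]1(COC3=O)[C@@H](OC(C)=O)CC[C@@](C)(COC(C)=O)[C@H]1CO | intermediate
29 | CNP0105570.2 | C=C1C(=O)[C@]23C[C@H]1CC[C@H]2[C@]1(COC3=O)[C@@H](OC(C)=O)CC[C@@](C)(COC(C)=O)[C@H]1CO | target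

**Step count and risks**
Total steps: 23. Longest linear sequence: 20 steps (steps 1–12 and 16–23); steps 13–15 are a three-step side branch.

Step 18 (cycloaddition). The ester must leave its preferred conformation to reach the diene, so the reaction may be slow. The transition state with the tether carbonyl exo (C15 anti to H9) or attack on the other diene face may also compete. The fallback sets out from 15 and comes back at 23. The C20 hydroxyl of 15 is esterified with commercial 2-bromoacrylic acid (EDC·HCl, DMAP) to the C20 2-bromoacrylate F1, and C1–OH is acetylated (Ac2O, DMAP) to the acetate F2. The more electron-poor α-bromoacrylate should cyclize at lower temperature (PhMe, 110 °C) to the α-bromo lactone F3, in which the configuration at C8 no longer matters. A Keck radical allylation with tributyl(2-bromoallyl)stannane (AIBN, PhH, 80 °C) then sets C8 at the planar lactone radical. The 2-bromoallyl group is expected to enter syn to H9, giving the less strained cis lactone junction, which is 23. This fallback corrects the ring fusion but not the diene face.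

Step 9 (alkynylation). Fluoride may open the siloxane before the ethynyl donor is consumed, the hindered enolate may react slowly, or the alkyne may enter on the concave face. The fallback sets out from 10 and comes back at 15, and avoids fluoride and tin. Michael addition of 10 to phenyl vinyl sulfoxide (DBU cat., THF) gives the sulfoxide F4. Thermal syn-elimination of benzenesulfenic acid (PhMe, 110 °C) gives the C10-vinyl keto ester F5. LiBH4 reduction as in step 10 gives the vinyl diol F6. A Heck reaction with 14 (Pd(OAc)2, P(o-tol)3, Et3N, MeCN, 80 °C) then forms the (E,E)-silyl diene 15; the quaternary C10 leaves no β-hydrogen on that side. The facial preference at C10 is still substrate-controlled in this fallback.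

Step 20 (opening of the silicon tether). The acid may shift the C12=C13 alkene or cleave the Si–O bond incompletely, and the basic peroxide may hydrolyse acetates. The fallback sets out from 24 and comes back at 26. The siloxane is opened at silicon by fluoride in the presence of the acyl donor (CsF, Ac2O, MeCN, rt), which gives the C19 acetate fluorosilane F7 without acid. Oxidation under neutral conditions (H2O2, KHF2, DMF) then gives 26.

**Further compounds**
F1 | step 18 | C20 2-bromoacrylate of diol 15 | O[C@H]1CC[C@@]2(C)CO[Si](C)(C)C[C@H]2[C@@]1(/C=C/C=C/[Si](C)(C)C)COC(=O)C(Br)=C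
F2 | step 18 | C1 acetate of F1 | CC(=O)O[C@H]1CC[C@@]2(C)CO[Si](C)(C)C[C@H]2[C@@]1(/C=C/C=C/[Si](C)(C)C)COC(=O)C(Br)=C
F3 | step 18 | α-bromo lactone cycloadduct, C8 unassigned | BrC12C[C@@H]([Si](C)(C)C)C=C[C@H]1[C@]3(COC2=O)[C@@H](OC(C)=O)CC[C@@]4(C)CO[Si](C)(C)C[C@@H]34
F4 | step 9 | C10 2-(phenylsulfinyl)ethyl keto ester | O=C1CC[C@@]2(C)CO[Si](C)(C)C[C@H]2[C@@]1(CCS(=O)c3ccccc3)C(=O)OC
F5 | step 9 | C10-vinyl keto ester | O=C1CC[C@@]2(C)CO[Si](C)(C)C[C@H]2[C@@]1(C=C)C(=O)OC
F6 | step 9 | C10-vinyl C1,C20-diol | O[C@H]1CC[C@@]2(C)CO[Si](C)(C)C[C@H]2[C@@]1(C=C)CO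
F7 | step 20 | C19 acetate with C6–SiMe2F (fluorosilane) | C=C(Br)C[C@]12CC=CC[C@H]1[C@]1(COC2=O)[C@@H](OC(C)=O)CC[C@@](C)(COC(C)=O)[C@H]1C[Si](C)(C)F
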